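Readings and results stem from a simulated flask for an exercise; scatter was added.

In the north-west run substrate outnumbered free catalyst 200 to one, so the balance I wrote first was that of the catalyst: how much of it is still working at a given time.

| flask | substrate | free catalyst | time |
|---|---|---|---|
| north-west | 0.300 M | 0.00150 M |  |
| north | 0.150 M | 0.00150 M |  |
| north-east | 0.300 M | 0.00450 M |  |
| south | 0.600 M | 7.50 × 10⁻⁴ M | 140 h |

- north-west run (time / h: [target] / M): 6.2: 0.0694; 19: 0.1374; 36: 0.1828; 57: 0.2160; 82: 0.2379; 110: 0.2585; 140: 0.2709
- north run (time / h: [target] / M): 6.2: 0.0351; 19: 0.0683; 36: 0.0919; 57: 0.1073; 82: 0.1190; 110: 0.1272; 140: 0.1322
- north-east run (time / h: [target] / M): 6.2: 0.1153; 19: 0.1819; 36: 0.2167; 57: 0.2408; 82: 0.2579; 110: 0.2691; 140: 0.2782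

(each reading ± 9 × 10⁻⁴ M)

1. how the opening rate goes with [substrate] round the charge of the north-west run: the exponent of the rate at two percent of substrate gone to target (one fixed amount of target, the same in the runs compared)
2. how the opening rate goes with [free catalyst] round the charge of the north-west run: the exponent of the rate at two percent of substrate gone to target
3. target in the south run at 140 h, as a share of the substrate charged

- Overall: substrate -> target, with free catalyst as catalyst.
- Constant volume, constant temperature.
- Readings of a species count what is bound in complexes too.
- An order is taken over about fifteen percent of the charge, up and down.

I measured progress by L, the logarithm of the substrate charged over the substrate remaining, with the target reading giving what remains.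

I began with the main step alone, a pseudo-first-order step whose catalyst lasts. The first north-west reading gives a slope of L of 0.0424 /h. The south run has half that catalyst, so:

L(south, 140 h) = 2.97, a share of 94.9 %

The same rule fails on the simulated runs. At 140 h the north-west run stands at L = 2.33, so the north-east run should reach 7.00, yet it reads 2.62.

Next I added catalyst loss. A first-order loss still leaves L proportional to the charge, but a loss going with the square of [free catalyst] makes the reciprocal of [free catalyst] climb in a straight line. Late on, once that climb has left the starting value far behind, L grows with the logarithm of the charge. So I kept the catalyst gain, the rise of L at 140 h per unit of ln[free catalyst] charged, at the substrate charge of the north-west run, which read 0.263.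

L(south, 140 h) = 2.33 − 0.263 × ln(2.00) = 2.15, a share of 88.4 %

Last came the charge, twice the north-west one in the south run. The north run reads L = 2.13, so the step from north to north-west adds 0.202. If that step repeated, the share would be 90.5 %. I committed to 88.4 % and kept the higher figure as my upper edge.

The forecast gave orders of 1 in substrate and 0.7 in free catalyst, and 88 % for the south run, a little below my figure. It read the late slopes as “catalyst loss or sequestration that is higher than first order in catalyst”.

The flask ran by these steps:

    free catalyst + substrate ⇌ catalyst-substrate complex (145.1 /M/h, 59.76 /h)
    catalyst-substrate complex → target + free catalyst (24.95 /h)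
    2 free catalyst → 2 spent catalyst (88.92 /M/h)
    substrate → target (0.009324 /h)

The south run gave 88.5 %, with orders of 0.79 in substrate and 0.80 in free catalyst. At one fixed amount of target, the north run went at 0.54 of the north-west rate, where an order of 1 asks for 0.500. The south share means L = 2.17. Moving that to the north-west catalyst with the catalyst gain gives 2.35, against the 2.33 read in the north-west run at 140 h, where the scatter of that one reading is worth 0.0309 on L.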